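**Strategy.** Ring atoms are numbered C1 (bears the side chain), C2, C3 (CHOH), C4, C5 (C–OMe), C6 (CHOAc). C6 is an allylic carbinol attached to the trisubstituted C1=C2 alkene, so the cyclohexa-1,4-diene ring is closed last by an intramolecular Nozaki–Hiyama–Kishi addition: the (Z)-alkenyl iodide at C1 adds to an α-methoxy enal at C6, forming the C1–C6 bond and the C6 stereocentre, trans to the C3 silyl ether, in one neutral operation. The precursor is an acyclic (2E,5Z)-6-iodo-2-methoxydienal, built from an (R)-epichlorohydrin-derived alkyne and a four-carbon methoxy enal by asymmetric alkynylation and hydroxyl-directed trans-hydroalumination–iodination.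

Key step: step 12

Remark on numbering: in the open-chain intermediates 14–19, chain C1 = ring C6, chain C4 = ring C3, chain C6 = ring C1 and chain C8 = the side-chain carbinol.

Assumption: (S,S)-ProPhenol is taken to deliver the alkynyl group to the Si face of aldehyde 12. If MTPA ester analysis of 14 shows the opposite sense, (R,R)-ProPhenol is used and nothing else changes.

Remark on handling: compounds 14–23 contain an acid-labile 3-oxy-1-methoxyallyl unit, so all chromatography should use Et3N-deactivated silica.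

**Step 1**
Reactants: 1 (R)-epichlorohydrin; 2 decylmagnesium bromide
Product: 3 (R)-1-chlorotridecan-2-ol
Conditions: CuI (10 mol%), THF, −40 to −20 °C; aq NH4Cl
Reagents that add atoms: none
Why: Copper-catalysed Grignard opening of the epoxide at its unsubstituted carbon (SN2) should leave the chiral-pool C–O stereocentre untouched.

**Step 2**
Reactants: 3 (R)-1-chlorotridecan-2-ol; 4 lithium acetylide–ethylenediamine complex
Product: 6 (R)-pentadec-1-yn-4-ol, via (R)-2-undecyloxirane 5 (not isolated)
Conditions: 4 (3 equiv), DMSO, 0 °C to rt; H2O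
Reagents that add atoms: none
Why: Excess acetylide should first close the chlorohydrin to epoxide 5 (intramolecular SN2 at the CH2Cl carbon) and then open 5 at its terminal carbon, so the (R) centre is never a reacting atom.

**Step 3**
Reactants: 6 (R)-pentadec-1-yn-4-ol
Product: 7 (R)-triethyl(pentadec-1-yn-4-yloxy)silane
Conditions: TESCl, imidazole, CH2Cl2, 0 °C to rt
Reagents that add atoms: chlorotriethylsilane, CC[Si](Cl)(CC)CC
Why: Standard silylation gives a hydride-stable ether that can later be removed in the presence of a tert-butyldimethylsilyl ether.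

**Step 4**
Reactants: 8 propargyl alcohol
Product: 9 triethyl(prop-2-yn-1-yloxy)silane
Conditions: TESCl, imidazole, CH2Cl2, 0 °C
Reagents that add atoms: chlorotriethylsilane, CC[Si](Cl)(CC)CC
Why: Standard silylation of a primary alcohol.

**Step 5**
Reactants: 9 triethyl(prop-2-yn-1-yloxy)silane
Product: 11 4-(triethylsilyloxy)but-2-ynal, via lithium acetylide 10 (not isolated)
Conditions: n-C4H9Li, THF, −78 °C; DMF; inverse quench into aq KH2PO4
Reagents that add atoms: N,N-dimethylformamide, CN(C)C=O
Why: Formylation of a lithium acetylide with DMF, where the buffered inverse quench should prevent conjugate addition of the liberated dimethylamine.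

**Step 6**
Reactants: 11 4-(triethylsilyloxy)but-2-ynal
Product: 12 (E)-3-methoxy-4-(triethylsilyloxy)but-2-enal
Conditions: CH3OH, NaOCH3 (5 mol%), 0 °C; AcOH (5 mol%)
Reagents that add atoms: methanol, CO
Why: Oxa-Michael addition of methoxide to the ynal places OMe on the β-carbon, and reversible addition should equilibrate the product to the (E)-isomer (formyl anti to OMe, syn to CH2O), the stable geometry of β-alkoxy enals and enoates.

**Step 7**
Reactants: 7 (R)-triethyl(pentadec-1-yn-4-yloxy)silane; 12 (E)-3-methoxy-4-(triethylsilyloxy)but-2-enal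
Product: 14 (2E,4R,8R)-2-methoxy-1,8-bis(triethylsilyloxy)nonadec-2-en-5-yn-4-ol, via alkynyl(methyl)zinc 13 (not isolated)
Conditions: (S,S)-ProPhenol (20 mol%), Ph3P=O (40 mol%), Zn(CH3)2 (3 equiv), 7 (2 equiv, excess recovered), toluene, 0 to 4 °C; aq NH4Cl
Reagents that add atoms: none
Why: Dinuclear zinc–ProPhenol-catalysed enantioselective alkynylation of an α,β-unsaturated aldehyde, in which the chiral pocket should deliver alkynylzinc 13 to the Si face of the formyl group and set the (4R) carbinol (ring C3).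

**Step 8**
Reactants: 14 (2E,4R,8R)-2-methoxy-1,8-bis(triethylsilyloxy)nonadec-2-en-5-yn-4-ol
Product: 16 (2E,4R,5Z,8R)-6-iodo-2-methoxy-1,8-bis(triethylsilyloxy)nonadeca-2,5-dien-4-ol, via cyclic alkenylaluminate 15 (not isolated)
Conditions: NaAlH2(OCH2CH2OCH3)2 (2 equiv), THF, 0 °C to rt; EtOAc; I2, THF, −78 to 0 °C; aq Na2S2O3, aq potassium sodium tartrate
Reagents that add atoms: iodine, II
Why: In this trans-hydroalumination of a propargylic alcohol the aluminium alkoxide delivers hydride to the proximal alkyne carbon, so the C–Al bond of 15 sits on the distal carbon cis to the carbinol and iodinolysis with retention should give the (5Z)-6-iodoalkene.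

**Step 9**
Reactants: 16 (2E,4R,5Z,8R)-6-iodo-2-methoxy-1,8-bis(triethylsilyloxy)nonadeca-2,5-dien-4-ol
Product: 17 tert-butyl{[(2E,4R,5Z,8R)-6-iodo-2-methoxy-1,8-bis(triethylsilyloxy)nonadeca-2,5-dien-4-yl]oxy}dimethylsilane
Conditions: TBSCl, imidazole, DMF, rt
Reagents that add atoms: tert-butylchlorodimethylsilane, CC(C)(C)[Si](C)(C)Cl
Why: Non-acidic silylation of the bis-allylic alcohol blocks lactol and furan formation once the aldehyde is unveiled and distinguishes this oxygen from the two that will be acetylated.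

**Step 10**
Reactants: 17 tert-butyl{[(2E,4R,5Z,8R)-6-iodo-2-methoxy-1,8-bis(triethylsilyloxy)nonadeca-2,5-dien-4-yl]oxy}dimethylsilane
Product: 18 (2E,4R,5Z,8R)-4-(tert-butyldimethylsilyloxy)-6-iodo-2-methoxynonadeca-2,5-diene-1,8-diol
Conditions: HF·pyridine, excess pyridine, THF, 0 °C; aq NaHCO3
Reagents that add atoms: none
Why: Fluoride-mediated desilylation, in which the two triethylsilyl ethers should cleave far faster than the hindered secondary tert-butyldimethylsilyl ether while the pyridine buffer protects the enol ether.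

**Step 11**
Reactants: 18 (2E,4R,5Z,8R)-4-(tert-butyldimethylsilyloxy)-6-iodo-2-methoxynonadeca-2,5-diene-1,8-diol
Product: 19 (2E,4R,5Z,8R)-4-(tert-butyldimethylsilyloxy)-8-hydroxy-6-iodo-2-methoxynonadeca-2,5-dienal
Conditions: MnO2 (activated, 20 equiv), CH2Cl2, rt
Reagents that add atoms: none
Why: MnO2 should oxidise only the allylic primary alcohol, leave the saturated secondary hydroxyl alone, and preserve the enol ether and both alkene geometries under neutral heterogeneous conditions.

**Step 12**
Reactants: 19 (2E,4R,5Z,8R)-4-(tert-butyldimethylsilyloxy)-8-hydroxy-6-iodo-2-methoxynonadeca-2,5-dienal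
Product: 21 (1S,4S)-4-(tert-butyldimethylsilyloxy)-6-[(2R)-2-hydroxytridecyl]-2-methoxycyclohexa-2,5-dien-1-ol, via alkenylchromium dichloride 20 (not isolated)
Conditions: CrCl2 (8 equiv), NiCl2 (1 mol% of CrCl2), degassed DMSO (0.005 M), rt; aq sodium serinate, pH 7–8
Reagents that add atoms: none
Why: Zerovalent nickel, formed from NiCl2 by CrCl2, inserts into the C1–I bond and hands the alkenyl group with retention of the Z geometry to trivalent chromium; alkenylchromium 20 then adds to the C6 aldehyde through a chromium-bridged four-centre transition state to give the chromium alkoxide of 21. The closest known reaction type is the intramolecular Nozaki–Hiyama–Kishi alkenyl iodide–aldehyde coupling, which is well established for six-membered and larger carbocycles. The six-membered ring is closed in the 6-exo-trig mode, the (5Z)-iodoalkene and the (2E)-enal holding C1 and C6 on the same side of the C3 hinge. The new stereocentre C6 is controlled by C3: in the boat-like transition state the forming C6–O–Cr bond should lie pseudoaxial (it is delivered from chromium on C1 and avoids the flanking C5–OMe and C1–CH2 groups), and the bulky C3 silyloxy group takes the pseudoequatorial site to escape the 1,4-flagpole contact, which should place the two oxygens trans (1S,4S). The step needs chemoselectivity for the C–I bond over the aldehyde, free hydroxyl, enol ether and silyl ether, retention of both alkene geometries, and the absence of acid or base that would aromatise the 1,4-dioxygenated cyclohexadiene; the non-basic alkenylchromium and the neutral work-up should secure all three.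

**Step 13**
Reactants: 21 (1S,4S)-4-(tert-butyldimethylsilyloxy)-6-[(2R)-2-hydroxytridecyl]-2-methoxycyclohexa-2,5-dien-1-ol
Product: 22 (1S,4S)-6-[(2R)-2-acetoxytridecyl]-4-(tert-butyldimethylsilyloxy)-2-methoxycyclohexa-2,5-dien-1-yl acetate
Conditions: Ac2O, pyridine, DMAP (cat.), CH2Cl2, 0 °C
Reagents that add atoms: acetic anhydride, CC(=O)OC(C)=O
Why: DMAP-catalysed acylation installs both acetates in one operation with retention at both carbinol carbons.

**Step 14**
Reactants: 22 (1S,4S)-6-[(2R)-2-acetoxytridecyl]-4-(tert-butyldimethylsilyloxy)-2-methoxycyclohexa-2,5-dien-1-yl acetate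
Product: 23 (1S,4S)-6-[(2R)-2-acetoxytridecyl]-4-hydroxy-2-methoxycyclohexa-2,5-dien-1-yl acetate (target)
Conditions: Bu4NF/AcOH (1:1), THF, 0 °C to rt; pH 7 phosphate buffer
Reagents that add atoms: none
Why: Acetic-acid-buffered fluoride desilylation at near-neutral pH should avoid acetate cleavage and acid-triggered aromatisation, and the trans-1,4 arrangement rules out acetyl migration.

**Compound list**

1 | (R)-epichlorohydrin | ClC[C@H]1CO1 | starting material
2 | decylmagnesium bromide | CCCCCCCCCC[Mg]Br | starting material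
3 | (R)-1-chlorotridecan-2-ol | ClC[C@H](O)CCCCCCCCCCC | intermediate
4 | lithium acetylide–ethylenediamine complex | [Li]C#C.NCCN | starting material
5 | (R)-2-undecyloxirane (not isolated) | CCCCCCCCCCC[C@@H]1CO1 | intermediate
6 | (R)-pentadec-1-yn-4-ol | C#CC[C@H](O)CCCCCCCCCCC | intermediate
7 | (R)-triethyl(pentadec-1-yn-4-yloxy)silane | C#CC[C@H](O[Si](CC)(CC)CC)CCCCCCCCCCC | intermediate
8 | propargyl alcohol | C#CCO | starting material
9 | triethyl(prop-2-yn-1-yloxy)silane | C#CCO[Si](CC)(CC)CC | intermediate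
10 | [3-(triethylsilyloxy)prop-1-yn-1-yl]lithium (not isolated) | [Li]C#CCO[Si](CC)(CC)CC | intermediate
11 | 4-(triethylsilyloxy)but-2-ynal | O=CC#CCO[Si](CC)(CC)CC | intermediate
12 | (E)-3-methoxy-4-(triethylsilyloxy)but-2-enal | CO/C(CO[Si](CC)(CC)CC)=C/C=O | intermediate
13 | methyl[(R)-4-(triethylsilyloxy)pentadec-1-yn-1-yl]zinc (not isolated) | C[Zn]C#CC[C@H](O[Si](CC)(CC)CC)CCCCCCCCCCC | intermediate
14 | (2E,4R,8R)-2-methoxy-1,8-bis(triethylsilyloxy)nonadec-2-en-5-yn-4-ol | CCCCCCCCCCC[C@@H](O[Si](CC)(CC)CC)CC#C[C@H](O)/C=C(/OC)CO[Si](CC)(CC)CC | intermediate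
15 | sodium cyclic alkenylaluminate (2,5-dihydro-1,2-oxaluminole from 14, Al bearing two 2-methoxyethoxy groups; not isolated) | [Na+].CCCCCCCCCCC[C@@H](O[Si](CC)(CC)CC)CC1=C[C@@H](/C=C(/OC)CO[Si](CC)(CC)CC)O[Al-]1(OCCOC)OCCOC | intermediate
16 | (2E,4R,5Z,8R)-6-iodo-2-methoxy-1,8-bis(triethylsilyloxy)nonadeca-2,5-dien-4-ol | CCCCCCCCCCC[C@@H](O[Si](CC)(CC)CC)C/C(I)=C/[C@H](O)/C=C(/OC)CO[Si](CC)(CC)CC | intermediate
17 | tert-butyl{[(2E,4R,5Z,8R)-6-iodo-2-methoxy-1,8-bis(triethylsilyloxy)nonadeca-2,5-dien-4-yl]oxy}dimethylsilane | CCCCCCCCCCC[C@@H](O[Si](CC)(CC)CC)C/C(I)=C/[C@H](O[Si](C)(C)C(C)(C)C)/C=C(/OC)CO[Si](CC)(CC)CC | intermediate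
18 | (2E,4R,5Z,8R)-4-(tert-butyldimethylsilyloxy)-6-iodo-2-methoxynonadeca-2,5-diene-1,8-diol | CCCCCCCCCCC[C@@H](O)C/C(I)=C/[C@H](O[Si](C)(C)C(C)(C)C)/C=C(/OC)CO | intermediate
19 | (2E,4R,5Z,8R)-4-(tert-butyldimethylsilyloxy)-8-hydroxy-6-iodo-2-methoxynonadeca-2,5-dienal | CCCCCCCCCCC[C@@H](O)C/C(I)=C/[C@H](O[Si](C)(C)C(C)(C)C)/C=C(/OC)C=O | intermediate
20 | alkenylchromium dichloride from 19 (trivalent chromium on chain C6; not isolated) | CCCCCCCCCCC[C@@H](O)C/C([Cr](Cl)Cl)=C/[C@H](O[Si](C)(C)C(C)(C)C)/C=C(/OC)C=O | intermediate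
21 | (1S,4S)-4-(tert-butyldimethylsilyloxy)-6-[(2R)-2-hydroxytridecyl]-2-methoxycyclohexa-2,5-dien-1-ol | CCCCCCCCCCC[C@@H](O)CC1=C[C@H](O[Si](C)(C)C(C)(C)C)C=C(OC)[C@H]1O | intermediate
22 | (1S,4S)-6-[(2R)-2-acetoxytridecyl]-4-(tert-butyldimethylsilyloxy)-2-methoxycyclohexa-2,5-dien-1-yl acetate | CCCCCCCCCCC[C@@H](OC(C)=O)CC1=C[C@H](O[Si](C)(C)C(C)(C)C)C=C(OC)[C@H]1OC(C)=O | intermediate
23 | (1S,4S)-6-[(2R)-2-acetoxytridecyl]-4-hydroxy-2-methoxycyclohexa-2,5-dien-1-yl acetate | CCCCCCCCCCC[C@H](CC1=C[C@H](O)C=C(OC)[C@H]1OC(C)=O)OC(C)=O | target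

**Total step count:** 14.
**Longest linear sequence:** 11 steps (steps 1–3, then 7–14; the branch through steps 4–6 is equally long).

**Steps most likely to fail**

Step 12 (key step). The risk is poor or reversed facial selectivity at C6 during ring closure, and protonolysis of the alkenylchromium by the nearby free hydroxyl. The fallback sets out from 19 and comes back at 22. Acetylation of 19 (Ac2O, pyridine) should give (2E,4R,5Z,8R)-4-(tert-butyldimethylsilyloxy)-6-iodo-2-methoxy-1-oxononadeca-2,5-dien-8-yl acetate F1. The same CrCl2/NiCl2 closure, through the alkenylchromium dichloride F2, should then give the trans alcohol (2R)-1-[(3S,6S)-3-(tert-butyldimethylsilyloxy)-6-hydroxy-5-methoxycyclohexa-1,4-dien-1-yl]tridecan-2-yl acetate F3 and/or its (3S,6R) epimer F4. F3 is acetylated with retention (Ac2O, pyridine, DMAP). F4 is submitted to a Mitsunobu reaction (AcOH, PPh3, diisopropyl azodicarboxylate) with inversion. Both epimers should thus converge on 22, so the ring closure no longer needs to be selective.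

Step 7. The risk is sluggish addition to the deactivated, vinylogous-formate aldehyde or insufficient enantioselectivity. The fallback sets out from 7 and 12 and comes back at 14. Deprotonation of 7 (n-C4H9Li, THF, −78 °C) gives [(R)-4-(triethylsilyloxy)pentadec-1-yn-1-yl]lithium F5, which adds to 12 to give the C4-epimeric (2E,8R)-2-methoxy-1,8-bis(triethylsilyloxy)nonadec-2-en-5-yn-4-ols F6. MnO2 oxidation gives (2E,8R)-2-methoxy-1,8-bis(triethylsilyloxy)nonadec-2-en-5-yn-4-one F7. Corey–Bakshi–Shibata reduction ((R)-2-methyl-CBS-oxazaborolidine, catecholborane, toluene, −78 °C), with the alkenyl group as the large and the alkynyl group as the small substituent, should then give 14.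

Step 6. The risk is incomplete E/Z equilibration (the Z-isomer cannot cyclise later) and partial loss of the triethylsilyl group in basic methanol. The fallback uses no numbered intermediate: it replaces 8, 9 and 11 by commercial methyl tetronate (4-methoxyfuran-2(5H)-one) F8, whose ring fixes the required geometry, and comes back at 12. Aminolysis (Al(CH3)3, MeNH(OMe)·HCl, CH2Cl2, 0 °C) should open the lactone to (E)-4-hydroxy-N,3-dimethoxy-N-methylbut-2-enamide F9. Silylation (TESCl, imidazole) gives (E)-N,3-dimethoxy-N-methyl-4-(triethylsilyloxy)but-2-enamide F10, and reduction with ((CH3)2CHCH2)2AlH (THF, −78 °C) should give 12.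

**Further compounds**

F1 | step 12 | (2E,4R,5Z,8R)-4-(tert-butyldimethylsilyloxy)-6-iodo-2-methoxy-1-oxononadeca-2,5-dien-8-yl acetate | CCCCCCCCCCC[C@@H](OC(C)=O)C/C(I)=C/[C@H](O[Si](C)(C)C(C)(C)C)/C=C(/OC)C=O
F2 | step 12 | alkenylchromium dichloride from F1 (trivalent chromium, not isolated) | CCCCCCCCCCC[C@@H](OC(C)=O)C/C([Cr](Cl)Cl)=C/[C@H](O[Si](C)(C)C(C)(C)C)/C=C(/OC)C=O
F3 | step 12 | (2R)-1-[(3S,6S)-3-(tert-butyldimethylsilyloxy)-6-hydroxy-5-methoxycyclohexa-1,4-dien-1-yl]tridecan-2-yl acetate | CCCCCCCCCCC[C@@H](OC(C)=O)CC1=C[C@H](O[Si](C)(C)C(C)(C)C)C=C(OC)[C@H]1O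
F4 | step 12 | (2R)-1-[(3S,6R)-3-(tert-butyldimethylsilyloxy)-6-hydroxy-5-methoxycyclohexa-1,4-dien-1-yl]tridecan-2-yl acetate | CCCCCCCCCCC[C@@H](OC(C)=O)CC1=C[C@H](O[Si](C)(C)C(C)(C)C)C=C(OC)[C@@H]1O
F5 | step 7 | [(R)-4-(triethylsilyloxy)pentadec-1-yn-1-yl]lithium | [Li]C#CC[C@H](O[Si](CC)(CC)CC)CCCCCCCCCCC
F6 | step 7 | (2E,8R)-2-methoxy-1,8-bis(triethylsilyloxy)nonadec-2-en-5-yn-4-ol, mixture of C4 epimers | CCCCCCCCCCC[C@@H](O[Si](CC)(CC)CC)CC#CC(O)/C=C(/OC)CO[Si](CC)(CC)CC
F7 | step 7 | (2E,8R)-2-methoxy-1,8-bis(triethylsilyloxy)nonadec-2-en-5-yn-4-one | CCCCCCCCCCC[C@@H](O[Si](CC)(CC)CC)CC#CC(=O)/C=C(/OC)CO[Si](CC)(CC)CC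
F8 | step 6 | methyl tetronate (4-methoxyfuran-2(5H)-one) | COC1=CC(=O)OC1
F9 | step 6 | (E)-4-hydroxy-N,3-dimethoxy-N-methylbut-2-enamide | CON(C)C(=O)/C=C(\CO)OC
F10 | step 6 | (E)-N,3-dimethoxy-N-methyl-4-(triethylsilyloxy)but-2-enamide | CON(C)C(=O)/C=C(\CO[Si](CC)(CC)CC)OC
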